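A small charge of partner, 1.20 M in theta against 1.76 M in delta, raises one question: which flask holds the larger excess x at 15 h, x being right-handed minus left-handed substrate over their sum?

| flask | left-handed substrate | right-handed substrate | partner | remark | time |
|---|---|---|---|---|---|
| green | 0.80 M | 0.80 M | 1.4 M | run made earlier |  |
| grey | 0.80 M | 0.80 M | 2.1 M | run made earlier |  |
| delta | 0.80 M | 0.80 M | 1.76 M |  | 15 h |
| theta | 0.80 M | 0.80 M | 1.20 M |  | 15 h |

- green (time / h: right-handed substrate / %, left-handed substrate / %): 0.833: 47, 36; 1.33: 45, 31; 2.00: 46, 27; 3.00: 40, 23; 5.00: 39, 16; 6.00: 35, 19; 10.0: 27, 14
- grey (time / h: right-handed substrate / %, left-handed substrate / %): 1.50: 45, 24; 3.00: 40, 17; 5.00: 35, 13; 6.00: 31, 11; 8.00: 25, 10; 10.0: 25, 11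

(each reading ± 1.5 percentage points)

- partner is single-handed; left-handed substrate and right-handed substrate are mirror images of each other, charged as a racemate, each of them at the stated concentration
- an excess is the difference of the two amounts in percent of their sum
- an excess is below zero if the other one leads
- the handed part of partner does not stay in what it makes, so the products of the two hands are mirror images too

- which one finishes higher in excess of right-handed substrate over left-handed substrate among what is left of the two ("neither" within 2 percentage points) (delta / theta / neither)
- excess of right-handed substrate over left-handed substrate among what is left of the two at the end, delta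
- excess of right-handed substrate over left-handed substrate among what is left of the two at the end, theta

I solve two extremes first. If x stayed frozen (kinetic control) at the last readings, taken at 10.0 h, green would give 31.7 % and grey 38.9 %. A straight line in partner, extended below green's charge for theta, then puts delta at 35.4 % and theta at 29.7 %. If the hands had reached their common end (thermodynamic control), x would be zero.

To place the real flasks between these, I look at right-handed substrate. From first to last reading it falls at a fractional rate of 0.0605 h⁻¹ in green, at 1.4 M of partner, and of 0.0692 h⁻¹ in grey, at 2.1 M, so I do not tie this loss to partner. I take the mean of the two as the erosion rate λ, 0.0648 h⁻¹, and assume that x shrinks at this fractional rate beyond the last readings, where left-handed substrate in grey reads 10 % and then 11 %.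

The 5.00 h still to run are half of the half-time of this erosion, so I place both flasks between the extremes. My reckoning gives delta 25.6 % and theta 21.4 %. So I commit to delta, ahead by 4.2 percentage points, a gap that a scatter of 1.5 points per reading can still blur.

The forecast says neither, with 28 % for delta and 29 % for theta, holding that “less partner means slower progress”. My reckoning puts delta ahead where the forecast puts neither.

The flask gives delta: 26.6 % in delta and 18.7 % in theta.

    partner + left-handed substrate → left-handed product (k = 0.00540 M⁻¹ min⁻¹)
    partner + right-handed substrate → right-handed product (k = 2.90 × 10⁻⁵ M⁻¹ min⁻¹)
    left-handed substrate ⇌ achiral form (K = 0.0410, k = 0.00340 min⁻¹)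
    right-handed substrate ⇌ achiral form (K = 0.0410, k = 0.00340 min⁻¹)
    achiral form → waste (k = 0.0180 min⁻¹)
    partner → decomposition product (k = 2.50 × 10⁻⁵ min⁻¹)
    2 partner → homo dimer (k = 8.00 × 10⁻⁴ M⁻¹ min⁻¹)

Green with only its partner moved to theta's 1.20 M stands at 26.1 % at 10.0 h. Carried at λ to 15 h, that becomes 18.9 %, beside the 18.7 % of theta. The neighbouring flask is theta left until 40 h. From 18.7 %, λ gives 3.70 % there, and that flask stands at 3.25 %.

The earlier runs and the new flask were computed on assumed constants; scatter was added.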